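## Retrosynthetic overview

1. The target is read as epimesquitol-(4β→6)-teracacidin. The C4 carbinol of the lower unit (benzylic, para to O7, labile to acid and to H2/Pd) is made last, by NaBH4 reduction of the C4 ketone after global debenzylation.
2. Key disconnection: ring C of the lower unit is cut at O1–C8a and C4a–C4, giving an aryne on ring A (C4a≡C8a, from an ortho-silylaryl triflate) and the syn α-benzyloxy-β-hydroxy Weinreb amide 22, which brings O1, C2, C3 and C4 with both stereocentres set.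
3. Enabling feature: in ring A of the lower unit, O1 (on C8a) and C4 (on C4a) sit on neighbouring carbons, C5 bears only H, and C8 bears an oxygen. A 3-alkoxy aryne would take the alkoxide at the wrong (distal) carbon, so the C8 oxygen is carried through the key step as a pinacolboryl group (σ-donor and alkoxide tether, directing O to C8a) and oxidised to 8-OH afterwards.
4. The interflavanyl bond C4(upper)–C6(lower) is made before the lower heterocycle exists, by silver-promoted coupling of the upper 4-thioether 30 with phenol 7, whose boron and silicon block C8 and C4a.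
5. Ring order: upper ring C (step 11, same annulation on triflate 8), then lower ring C (step 17). Both Weinreb amides come from syn-glycolate aldol reactions of the one imide 12 (dibutylboron enolate for the upper unit, diethylboron enolate for the lower unit).

Key step: step 17

Assumption: fluoride is taken to attack silicon at C4a of the aryl triflates while its binding to the boronate stays reversible. Bn = benzyl, Bpin = 4,4,5,5-tetramethyl-1,3,2-dioxaborolan-2-yl.

## Route

Step 1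
Reactants: 1 3-(benzyloxy)phenol
Product: 2 3-(benzyloxy)phenyl N,N-diethylcarbamate
Conditions: NaH, THF, 0 °C; ClC(O)NEt2, 0 °C to rt
Reagents that add atoms: N,N-diethylcarbamoyl chloride CCN(CC)C(Cl)=O
Why: O-carbamoylation of the sodium phenoxide installs the O-carbamate that steers the two directed ortho-metalations that follow.

Step 2
Reactants: 2 3-(benzyloxy)phenyl N,N-diethylcarbamate
Product: 4 3-(benzyloxy)-2-(Bpin)phenyl N,N-diethylcarbamate, via aryllithium 3 (not isolated)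
Conditions: s-BuLi, TMEDA, THF, −78 °C; iPrOBpin, −78 °C to rt; aq NH4Cl
Reagents that add atoms: 2-isopropoxy-4,4,5,5-tetramethyl-1,3,2-dioxaborolane CC(C)OB1OC(C)(C)C(C)(C)O1
Why: Directed ortho-metalation should occur at the carbon between the carbamate and the benzyloxy group (two cooperating directing groups), and the aryllithium is borylated at −78 °C before an anionic Fries shift can start.

Step 3
Reactants: 4 3-(benzyloxy)-2-(Bpin)phenyl N,N-diethylcarbamate
Product: 6 3-(benzyloxy)-2-(Bpin)-6-(trimethylsilyl)phenyl N,N-diethylcarbamate, via aryllithium 5 (not isolated)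
Conditions: Me3SiCl, then LiN(iPr)2, THF, −78 °C (in situ quench)
Reagents that add atoms: chlorotrimethylsilane C[Si](C)(C)Cl
Why: A second directed ortho-metalation at the only remaining position ortho to the carbamate, run with a hindered amide base and in situ silyl chloride trapping so that the boronate is not attacked.

Step 4
Reactants: 6 3-(benzyloxy)-2-(Bpin)-6-(trimethylsilyl)phenyl N,N-diethylcarbamate
Product: 7 3-(benzyloxy)-2-(Bpin)-6-(trimethylsilyl)phenol
Conditions: Cp2Zr(H)Cl, THF, rt; H2O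
Reagents that add atoms: none
Why: Reductive cleavage of the aryl O-carbamate by hydrozirconation of its carbonyl (loss of N,N-diethylformamide) should free the phenol without acid or base, so the C–Si and C–B bonds survive.

Step 5
Reactants: 7 3-(benzyloxy)-2-(Bpin)-6-(trimethylsilyl)phenol
Product: 8 3-(benzyloxy)-2-(Bpin)-6-(trimethylsilyl)phenyl trifluoromethanesulfonate
Conditions: (CF3SO2)2O, pyridine, CH2Cl2, 0 °C
Reagents that add atoms: trifluoromethanesulfonic anhydride O=S(=O)(OS(=O)(=O)C(F)(F)F)C(F)(F)F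
Why: O-sulfonylation of the phenol gives the ortho-silylaryl triflate, a fluoride-triggered aryne precursor with boron beside the future triple bond.

Step 6
Reactants: 9 (S)-4-benzyloxazolidin-2-one; 10 benzyloxyacetyl chloride
Product: 12 (S)-4-benzyl-3-(benzyloxyacetyl)oxazolidin-2-one, via lithiated oxazolidinone 11 (not isolated)
Conditions: n-BuLi, THF, −78 °C; 10, −78 to 0 °C
Reagents that add atoms: none
Why: N-acylation of the lithiated oxazolidinone gives the glycolate imide used for both aldol reactions.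

Step 7
Reactants: 12 (S)-4-benzyl-3-(benzyloxyacetyl)oxazolidin-2-one; 13 3,4-bis(benzyloxy)benzaldehyde
Product: 16 (S)-4-benzyl-3-[(2S,3R)-2-(benzyloxy)-3-[3,4-bis(benzyloxy)phenyl]-3-hydroxypropanoyl]oxazolidin-2-one, via boron enolate 14 (not isolated), via boron aldolate 15 (not isolated)
Conditions: Bu2BOTf, Et3N, CH2Cl2, −78 to 0 °C; 13, −78 to 0 °C; pH 7 buffer, MeOH, H2O2, 0 °C
Reagents that add atoms: none
Why: Evans syn-aldol reaction of the Z-dibutylboron enolate through a closed Zimmerman–Traxler transition state, in which the (S)-benzyl auxiliary shields one enolate face and sets (2S,3R).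

Step 8
Reactants: 16 (S)-4-benzyl-3-[(2S,3R)-2-(benzyloxy)-3-[3,4-bis(benzyloxy)phenyl]-3-hydroxypropanoyl]oxazolidin-2-one
Product: 17 (2S,3R)-2-(benzyloxy)-3-[3,4-bis(benzyloxy)phenyl]-3-hydroxy-N-methoxy-N-methylpropanamide
Conditions: Me3Al, MeNHOMe·HCl, CH2Cl2, 0 °C to rt; aq potassium sodium tartrate
Reagents that add atoms: N,O-dimethylhydroxylamine hydrochloride CNOC.Cl
Why: Weinreb transamidation with the aluminium amide, helped by the free β-hydroxyl, should displace the auxiliary without touching either stereocentre.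

Step 9
Reactants: 12 (S)-4-benzyl-3-(benzyloxyacetyl)oxazolidin-2-one; 18 4-(benzyloxy)benzaldehyde
Product: 21 (S)-4-benzyl-3-[(2S,3R)-2-(benzyloxy)-3-[4-(benzyloxy)phenyl]-3-hydroxypropanoyl]oxazolidin-2-one, via diethylboron enolate 19 (not isolated), via diethylboryl aldolate 20 (not isolated)
Conditions: Et3B, CF3SO3H, CH2Cl2, 0 °C to rt (gives Et2BOTf); 12, iPr2NEt, −78 to 0 °C; 18, −78 to 0 °C; pH 7 buffer, MeOH, H2O2, 0 °C
Reagents that add atoms: none
Why: Evans syn-aldol reaction of the Z-diethylboron enolate (Et2BOTf made in the flask from triethylborane and triflic acid) through the closed Zimmerman–Traxler transition state, in which the (S)-benzyl auxiliary shields one enolate face and sets C2 and C3 of the lower unit as (2S,3R) in the open chain, which becomes 2,3-cis on the ring.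

Step 10
Reactants: 21 (S)-4-benzyl-3-[(2S,3R)-2-(benzyloxy)-3-[4-(benzyloxy)phenyl]-3-hydroxypropanoyl]oxazolidin-2-one
Product: 22 (2S,3R)-2-(benzyloxy)-3-[4-(benzyloxy)phenyl]-3-hydroxy-N-methoxy-N-methylpropanamide
Conditions: Me3Al, MeNHOMe·HCl, CH2Cl2, 0 °C to rt; aq potassium sodium tartrate
Reagents that add atoms: N,O-dimethylhydroxylamine hydrochloride CNOC.Cl
Why: Weinreb transamidation as in step 8.

Step 11
Reactants: 17 (2S,3R)-2-(benzyloxy)-3-[3,4-bis(benzyloxy)phenyl]-3-hydroxy-N-methoxy-N-methylpropanamide; 8 3-(benzyloxy)-2-(Bpin)-6-(trimethylsilyl)phenyl trifluoromethanesulfonate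
Product: 26 (2R,3S)-3,7-bis(benzyloxy)-2-[3,4-bis(benzyloxy)phenyl]-8-(Bpin)chroman-4-one, via alkoxyborate 23 (not isolated), via aryne 24 (not isolated), via hemiaminal alkoxide 25 (not isolated)
Conditions: NaH, THF, 0 °C (17 and 8 premixed); CsF, 18-crown-6, THF, 0 °C to rt; aq NH4Cl, 0 °C
Reagents that add atoms: none
Why: Proposed new method: the alkoxide of 17, held on the boron of 8 as ate complex 23, should be delivered to the boron-bearing end of the fluoride-generated 3-boryl aryne 24, after which the aryl anion acylates itself on the Weinreb amide (6-exo-trig) to the tetrahedral adduct 25; the closest known reaction types are the aryne annulation of salicylate esters to xanthones and the ortho-selective addition of nucleophiles to 3-borylarynes, and no stereocentre is formed because C2 and C3 come unchanged from 17.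

Step 12
Reactants: 26 (2R,3S)-3,7-bis(benzyloxy)-2-[3,4-bis(benzyloxy)phenyl]-8-(Bpin)chroman-4-one
Product: 28 (2R,3R,4R)-3,7-bis(benzyloxy)-2-[3,4-bis(benzyloxy)phenyl]chromane-4,8-diol, via boronate alcohol 27 (not isolated)
Conditions: NaBH4, THF/MeOH, −20 °C; then aq NaOH, H2O2, 0 °C to rt
Reagents that add atoms: hydrogen peroxide OO
Why: Hydride reduction from the face anti to the axial 3-benzyloxy group gives the 3,4-cis alcohol (its configuration is lost later), and alkaline peroxide oxidation of the aryl boronate (1,2-shift from boron to oxygen) then unveils the 8-hydroxyl once no enolisable ketone is left.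

Step 13
Reactants: 28 (2R,3R,4R)-3,7-bis(benzyloxy)-2-[3,4-bis(benzyloxy)phenyl]chromane-4,8-diol
Product: 29 (2R,3R,4R)-3,7,8-tris(benzyloxy)-2-[3,4-bis(benzyloxy)phenyl]chroman-4-ol
Conditions: BnBr, K2CO3, acetone, 50 °C
Reagents that add atoms: benzyl bromide BrCc1ccccc1
Why: Williamson etherification of the phenol only, since K2CO3 does not deprotonate the secondary alcohol.

Step 14
Reactants: 29 (2R,3R,4R)-3,7,8-tris(benzyloxy)-2-[3,4-bis(benzyloxy)phenyl]chroman-4-ol
Product: 30 (2R,3S,4S)-3,7,8-tris(benzyloxy)-2-[3,4-bis(benzyloxy)phenyl]-4-(benzylsulfanyl)chromane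
Conditions: BnSH (excess), BF3·OEt2 (cat.), CH2Cl2, −40 to 0 °C
Reagents that add atoms: phenylmethanethiol SCc1ccccc1
Why: Lewis-acid ionisation of the benzylic 4-hydroxyl to the cation stabilised by the para 7-benzyloxy group and capture by the thiol trans to the 3-benzyloxy group (SN1 thiolysis, as in proanthocyanidin thiolysis) should give the 4β-thioether, a leaving group that a thiophilic promoter can address without acid.

Step 15
Reactants: 30 (2R,3S,4S)-3,7,8-tris(benzyloxy)-2-[3,4-bis(benzyloxy)phenyl]-4-(benzylsulfanyl)chromane; 7 3-(benzyloxy)-2-(Bpin)-6-(trimethylsilyl)phenol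
Product: 31 3-(benzyloxy)-2-(Bpin)-6-(trimethylsilyl)-4-[(2R,3R)-3,7,8-tris(benzyloxy)-2-[3,4-bis(benzyloxy)phenyl]chroman-4β-yl]phenol (3,4-trans)
Conditions: AgBF4, 2,6-di-tert-butyl-4-methylpyridine, 4 Å MS, THF, 0 °C, dark; 7 in threefold excess
Reagents that add atoms: none
Why: Thiophilic activation of the C4 thioether under buffered conditions gives the flavan-4-yl cation, which the phenol should capture by Friedel–Crafts alkylation at its only free activated carbon (para to OH, the other two blocked by boron and silicon) and from the face anti to the 3-benzyloxy group, giving the 4β (3,4-trans) bond as in couplings of 2,3-cis flavan-4-yl cations.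

Step 16
Reactants: 31 the phenol from step 15
Product: 32 trifluoromethanesulfonate of 31
Conditions: (CF3SO2)2O, pyridine, CH2Cl2, −20 to 0 °C
Reagents that add atoms: trifluoromethanesulfonic anhydride O=S(=O)(OS(=O)(=O)C(F)(F)F)C(F)(F)F
Why: O-sulfonylation of the only free hydroxyl turns ring A of the future lower unit into an ortho-silylaryl triflate.

Step 17
Reactants: 32 trifluoromethanesulfonate of 31; 22 (2S,3R)-2-(benzyloxy)-3-[4-(benzyloxy)phenyl]-3-hydroxy-N-methoxy-N-methylpropanamide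
Product: 36 per-O-benzyl dimer boronate ketone (lower unit: (2R,3S)-3,7-bis(benzyloxy)-8-(Bpin)chroman-4-one), via alkoxyborate 33 (not isolated), via aryne 34 (not isolated), via hemiaminal alkoxide 35 (not isolated)
Conditions: NaH, THF, 0 °C (32 and 22, 1.5 equiv, premixed); CsF, 18-crown-6, THF, 0 °C to rt; aq NH4Cl, 0 °C
Reagents that add atoms: none
Why: Proposed new method: the alkoxide of 22 first binds the Lewis-acidic boron on C8 of 32 (ate complex 33), fluoride then strips silicon from C4a and triflate leaves from C8a to give the 3-boryl aryne 34 (C4a≡C8a, flanked by the borate on C8 and by H on C5), and because the borate is a σ-donor that makes C8a the electrophilic end and also holds the alkoxide one atom away, the oxygen should move from boron to C8a by an in-plane four-centre shift instead of adding to the distal carbon C4a as it would beside an alkoxy group. The aryl anion left on C4a then adds to the N-methoxy-N-methylamide carbonyl, and the hemiaminal alkoxide 35 keeps C4 tetrahedral until the ammonium chloride quench releases the ketone, so that no basic leaving group and no enolisable ketone is present while fluoride is. The closest known reaction types are the aryne annulation of salicylate esters to xanthones (O-arylation, then acylation of the aryl anion) and the ortho-selective addition of nucleophiles to 3-borylarynes. One ring is closed, the pyranone ring C of the lower unit, by a polar aryne 1,2-difunctionalisation: O1–C8a by addition to the aryne, then C4a–C4 by 6-exo-trig acylation. No stereocentre is created, and C2 and C3 come unchanged from 22 (2S,3R in the chain, cis on the ring) because neither new bond touches them. The step needs site selectivity at the aryne (O on C8a, C on C4a), secured by the boron on C8 as director and tether, and acylation ahead of protonation of the aryl anion, secured by the aprotic solvent and the six-membered transition state.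

Step 18
Reactants: 36 the boronate ketone from step 17
Product: 37 the corresponding 8-hydroxy ketone (lower unit: (2R,3S)-3,7-bis(benzyloxy)-8-hydroxychroman-4-one)
Conditions: KHSO5 (as 2KHSO5·KHSO4·K2SO4), acetone/H2O, 0 °C, 10 min; aq NaHSO3
Reagents that add atoms: potassium peroxymonosulfate [K+].[O-]S(=O)(=O)OO
Why: Oxidation of the aryl boronate to the phenol by peroxymonosulfate (1,2-shift of the aryl group from boron to oxygen) runs without base, which spares the epimerisable 2,3-cis ketone.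

Step 19
Reactants: 37 the 8-hydroxy ketone from step 18
Product: 38 free phenolic dimer ketone (lower unit: (2R,3S)-3,7,8-trihydroxy-2-(4-hydroxyphenyl)chroman-4-one)
Conditions: H2 (1 atm), Pd(OH)2/C, THF/MeOH, rt
Reagents that add atoms: none
Why: Hydrogenolysis of the eight benzyl ethers over Pd(OH)2/C should leave the electron-rich aryl ketone intact, and at this stage there is no benzylic C4 hydroxyl in the lower unit that could be lost.

Step 20
Reactants: 38 free phenolic dimer ketone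
Product: 39 target, epimesquitol-(4β→6)-teracacidin
Conditions: NaBH4, EtOH, 0 °C; AcOH to pH 6
Reagents that add atoms: none
Why: NaBH4 reduction of the dihydroflavonol-type ketone (the classical route from dihydroflavonols to flavan-3,4-diols) should deliver hydride anti to the axial 3-hydroxyl and so give the 3,4-cis (4R) alcohol of the all-cis lower unit.

## Compound list

1 | 3-(benzyloxy)phenol | Oc1cccc(OCc2ccccc2)c1 | starting material
2 | 3-(benzyloxy)phenyl N,N-diethylcarbamate | CCN(CC)C(=O)Oc1cccc(OCc2ccccc2)c1 | intermediate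
3 | 2-lithio derivative of 2 (lithium between the two oxygens) | CCN(CC)C(=O)Oc1cccc(OCc2ccccc2)c1[Li] | intermediate
4 | 3-(benzyloxy)-2-(Bpin)phenyl N,N-diethylcarbamate | CCN(CC)C(=O)Oc1cccc(OCc2ccccc2)c1B1OC(C)(C)C(C)(C)O1 | intermediate
5 | 6-lithio derivative of 4 | CCN(CC)C(=O)Oc1c([Li])ccc(OCc2ccccc2)c1B1OC(C)(C)C(C)(C)O1 | intermediate
6 | 3-(benzyloxy)-2-(Bpin)-6-(trimethylsilyl)phenyl N,N-diethylcarbamate | CCN(CC)C(=O)Oc1c([Si](C)(C)C)ccc(OCc2ccccc2)c1B1OC(C)(C)C(C)(C)O1 | intermediate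
7 | 3-(benzyloxy)-2-(Bpin)-6-(trimethylsilyl)phenol | Oc1c([Si](C)(C)C)ccc(OCc2ccccc2)c1B1OC(C)(C)C(C)(C)O1 | intermediate
8 | 3-(benzyloxy)-2-(Bpin)-6-(trimethylsilyl)phenyl trifluoromethanesulfonate | O=S(=O)(Oc1c([Si](C)(C)C)ccc(OCc2ccccc2)c1B1OC(C)(C)C(C)(C)O1)C(F)(F)F | intermediate
9 | (S)-4-benzyloxazolidin-2-one | O=C1N[C@@H](Cc2ccccc2)CO1 | starting material
10 | benzyloxyacetyl chloride | O=C(Cl)COCc1ccccc1 | starting material
11 | N-lithio-(S)-4-benzyloxazolidin-2-one | [Li]N1[C@@H](Cc2ccccc2)COC1=O | intermediate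
12 | (S)-4-benzyl-3-(benzyloxyacetyl)oxazolidin-2-one | O=C(COCc1ccccc1)N1C(=O)OC[C@@H]1Cc1ccccc1 | intermediate
13 | 3,4-bis(benzyloxy)benzaldehyde | O=Cc1ccc(OCc2ccccc2)c(OCc2ccccc2)c1 | starting material
14 | (Z)-dibutylboron enolate of 12 | CCCCB(CCCC)O/C(=C\OCc1ccccc1)N1C(=O)OC[C@@H]1Cc1ccccc1 | intermediate
15 | O-dibutylboryl aldolate of 16 | O=C([C@@H](OCc1ccccc1)[C@H](OB(CCCC)CCCC)c1ccc(OCc2ccccc2)c(OCc2ccccc2)c1)N1C(=O)OC[C@@H]1Cc1ccccc1 | intermediate
16 | (S)-4-benzyl-3-[(2S,3R)-2-(benzyloxy)-3-[3,4-bis(benzyloxy)phenyl]-3-hydroxypropanoyl]oxazolidin-2-one | O=C([C@@H](OCc1ccccc1)[C@H](O)c1ccc(OCc2ccccc2)c(OCc2ccccc2)c1)N1C(=O)OC[C@@H]1Cc1ccccc1 | intermediate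
17 | (2S,3R)-2-(benzyloxy)-3-[3,4-bis(benzyloxy)phenyl]-3-hydroxy-N-methoxy-N-methylpropanamide | CON(C)C(=O)[C@@H](OCc1ccccc1)[C@H](O)c1ccc(OCc2ccccc2)c(OCc2ccccc2)c1 | intermediate
18 | 4-(benzyloxy)benzaldehyde | O=Cc1ccc(OCc2ccccc2)cc1 | starting material
19 | (Z)-diethylboron enolate of 12 | CCB(CC)O/C(=C\OCc1ccccc1)N1C(=O)OC[C@@H]1Cc1ccccc1 | intermediate
20 | O-diethylboryl aldolate of 21 | O=C([C@@H](OCc1ccccc1)[C@H](OB(CC)CC)c1ccc(OCc2ccccc2)cc1)N1C(=O)OC[C@@H]1Cc1ccccc1 | intermediate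
21 | (S)-4-benzyl-3-[(2S,3R)-2-(benzyloxy)-3-[4-(benzyloxy)phenyl]-3-hydroxypropanoyl]oxazolidin-2-one | O=C([C@@H](OCc1ccccc1)[C@H](O)c1ccc(OCc2ccccc2)cc1)N1C(=O)OC[C@@H]1Cc1ccccc1 | intermediate
22 | (2S,3R)-2-(benzyloxy)-3-[4-(benzyloxy)phenyl]-3-hydroxy-N-methoxy-N-methylpropanamide | CON(C)C(=O)[C@@H](OCc1ccccc1)[C@H](O)c1ccc(OCc2ccccc2)cc1 | intermediate
23 | sodium alkoxyborate: β-alkoxide oxygen of 17 bound to the boron of 8 | [Na+].CON(C)C(=O)[C@@H](OCc1ccccc1)[C@H](O[B-]1(c2c(OCc3ccccc3)ccc([Si](C)(C)C)c2OS(=O)(=O)C(F)(F)F)OC(C)(C)C(C)(C)O1)c1ccc(OCc2ccccc2)c(OCc2ccccc2)c1 | intermediate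
24 | 3-boryl aryne: 23 after loss of the silyl group and triflate, triple bond between the two former sites | [Na+].CON(C)C(=O)[C@@H](OCc1ccccc1)[C@H](O[B-]1(C2=C(OCc3ccccc3)C=CC#C2)OC(C)(C)C(C)(C)O1)c1ccc(OCc2ccccc2)c(OCc2ccccc2)c1 | intermediate
25 | sodium N-methoxy-N-methyl hemiaminal alkoxide at C4 of 26 (cyclised tetrahedral adduct) | [Na+].CON(C)C1([O-])c2ccc(OCc3ccccc3)c(B3OC(C)(C)C(C)(C)O3)c2O[C@H](c2ccc(OCc3ccccc3)c(OCc3ccccc3)c2)[C@@H]1OCc1ccccc1 | intermediate
26 | (2R,3S)-3,7-bis(benzyloxy)-2-[3,4-bis(benzyloxy)phenyl]-8-(Bpin)chroman-4-one (2,3-cis) | O=C1c2ccc(OCc3ccccc3)c(B3OC(C)(C)C(C)(C)O3)c2O[C@H](c2ccc(OCc3ccccc3)c(OCc3ccccc3)c2)[C@@H]1OCc1ccccc1 | intermediate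
27 | (2R,3R,4R)-3,7-bis(benzyloxy)-2-[3,4-bis(benzyloxy)phenyl]-8-(Bpin)chroman-4-ol (all-cis) | O[C@@H]1c2ccc(OCc3ccccc3)c(B3OC(C)(C)C(C)(C)O3)c2O[C@H](c2ccc(OCc3ccccc3)c(OCc3ccccc3)c2)[C@@H]1OCc1ccccc1 | intermediate
28 | (2R,3R,4R)-3,7-bis(benzyloxy)-2-[3,4-bis(benzyloxy)phenyl]chromane-4,8-diol | O[C@@H]1c2ccc(OCc3ccccc3)c(O)c2O[C@H](c2ccc(OCc3ccccc3)c(OCc3ccccc3)c2)[C@@H]1OCc1ccccc1 | intermediate
29 | (2R,3R,4R)-3,7,8-tris(benzyloxy)-2-[3,4-bis(benzyloxy)phenyl]chroman-4-ol | O[C@@H]1c2ccc(OCc3ccccc3)c(OCc3ccccc3)c2O[C@H](c2ccc(OCc3ccccc3)c(OCc3ccccc3)c2)[C@@H]1OCc1ccccc1 | intermediate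
30 | (2R,3S,4S)-3,7,8-tris(benzyloxy)-2-[3,4-bis(benzyloxy)phenyl]-4-(benzylsulfanyl)chromane (2,3-cis-3,4-trans) | c1ccccc1CS[C@H]1c2ccc(OCc3ccccc3)c(OCc3ccccc3)c2O[C@H](c2ccc(OCc3ccccc3)c(OCc3ccccc3)c2)[C@@H]1OCc1ccccc1 | intermediate
31 | 3-(benzyloxy)-2-(Bpin)-6-(trimethylsilyl)phenol carrying at C4 the (2R,3R)-3,7,8-tris(benzyloxy)-2-[3,4-bis(benzyloxy)phenyl]chroman-4β-yl group (2,3-cis-3,4-trans) | Oc1c([Si](C)(C)C)cc([C@H]2c3ccc(OCc4ccccc4)c(OCc4ccccc4)c3O[C@H](c3ccc(OCc4ccccc4)c(OCc4ccccc4)c3)[C@@H]2OCc2ccccc2)c(OCc2ccccc2)c1B1OC(C)(C)C(C)(C)O1 | intermediate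
32 | trifluoromethanesulfonate of 31 | FC(F)(F)S(=O)(=O)Oc1c([Si](C)(C)C)cc([C@H]2c3ccc(OCc4ccccc4)c(OCc4ccccc4)c3O[C@H](c3ccc(OCc4ccccc4)c(OCc4ccccc4)c3)[C@@H]2OCc2ccccc2)c(OCc2ccccc2)c1B1OC(C)(C)C(C)(C)O1 | intermediate
33 | sodium alkoxyborate: β-alkoxide oxygen of 22 bound to the boron of 32 | [Na+].CON(C)C(=O)[C@@H](OCc1ccccc1)[C@H](O[B-]1(c2c(OCc3ccccc3)c([C@H]3c4ccc(OCc5ccccc5)c(OCc5ccccc5)c4O[C@H](c4ccc(OCc5ccccc5)c(OCc5ccccc5)c4)[C@@H]3OCc3ccccc3)cc([Si](C)(C)C)c2OS(=O)(=O)C(F)(F)F)OC(C)(C)C(C)(C)O1)c1ccc(OCc2ccccc2)cc1 | intermediate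
34 | 3-boryl aryne: 33 after loss of the silyl group and triflate (C4a≡C8a of the future lower ring A) | [Na+].CON(C)C(=O)[C@@H](OCc1ccccc1)[C@H](O[B-]1(C2=C(OCc3ccccc3)C([C@H]3c4ccc(OCc5ccccc5)c(OCc5ccccc5)c4O[C@H](c4ccc(OCc5ccccc5)c(OCc5ccccc5)c4)[C@@H]3OCc3ccccc3)=CC#C2)OC(C)(C)C(C)(C)O1)c1ccc(OCc2ccccc2)cc1 | intermediate
35 | sodium N-methoxy-N-methyl hemiaminal alkoxide at lower C4 of 36 (cyclised tetrahedral adduct) | [Na+].CON(C)C1([O-])c2cc([C@H]3c4ccc(OCc5ccccc5)c(OCc5ccccc5)c4O[C@H](c4ccc(OCc5ccccc5)c(OCc5ccccc5)c4)[C@@H]3OCc3ccccc3)c(OCc3ccccc3)c(B3OC(C)(C)C(C)(C)O3)c2O[C@H](c2ccc(OCc3ccccc3)cc2)[C@@H]1OCc1ccccc1 | intermediate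
36 | dimer: lower (2R,3S)-3,7-bis(benzyloxy)-2-[4-(benzyloxy)phenyl]-8-(Bpin)chroman-4-one bearing at C6 the upper per-O-benzyl (2R,3R)-flavan-4β-yl unit of 31 | C(c1ccccc1)Oc1ccc([C@H]2Oc3c(cc([C@H]4c5ccc(OCc6ccccc6)c(OCc6ccccc6)c5O[C@H](c5ccc(OCc6ccccc6)c(OCc6ccccc6)c5)[C@@H]4OCc4ccccc4)c(OCc4ccccc4)c3B3OC(C)(C)C(C)(C)O3)C(=O)[C@H]2OCc2ccccc2)cc1 | intermediate
37 | dimer as 36 but carrying an 8-hydroxyl in place of Bpin in the lower unit | C(c1ccccc1)Oc1ccc([C@H]2Oc3c(cc([C@H]4c5ccc(OCc6ccccc6)c(OCc6ccccc6)c5O[C@H](c5ccc(OCc6ccccc6)c(OCc6ccccc6)c5)[C@@H]4OCc4ccccc4)c(OCc4ccccc4)c3O)C(=O)[C@H]2OCc2ccccc2)cc1 | intermediate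
38 | free phenolic dimer ketone: upper (2R,3R,4S)-3,7,8,3',4'-pentahydroxyflavan-4-yl on C6 of lower (2R,3S)-3,7,8-trihydroxy-2-(4-hydroxyphenyl)chroman-4-one | Oc1ccc([C@H]2Oc3c(cc([C@H]4c5ccc(O)c(O)c5O[C@H](c5ccc(O)c(O)c5)[C@@H]4O)c(O)c3O)C(=O)[C@H]2O)cc1 | intermediate
39 | target: upper unit (2R,3R,4S), lower unit (2R,3R,4R), 4β→6 linked | Oc1ccc([C@H]2Oc3c(cc([C@H]4c5ccc(O)c(O)c5O[C@H](c5ccc(O)c(O)c5)[C@@H]4O)c(O)c3O)[C@@H](O)[C@H]2O)cc1 | target

## Step count and risks

Total step count: 20. Longest linear sequence: 15 steps (steps 1–5, then 11–20).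

The three steps most likely to fail:

1. Step 17 (Proposed new method). What may go wrong: delivery of the alkoxide to the distal aryne carbon, quenching of the aryl anion by proton transfer before it reaches the amide, retro-aldol cleavage of the free alkoxide, or fluoride-induced protodeboronation on the crowded ring. Fallback (known reactions only; sets out from 22 and 30, comes back at 38): 3-fluorocatechol would be benzylated (BnBr, K2CO3) to 1,2-bis(benzyloxy)-3-fluorobenzene F1 and lithiated ortho to fluorine with LiN(iPr)2 at −78 °C to 3,4-bis(benzyloxy)-2-fluorophenyllithium F2. Compound 22 would be silylated (Et3SiCl, imidazole) to its triethylsilyl ether F3, and F2 would add to F3 to give the ortho-fluoroaryl ketone F4 (Weinreb ketone synthesis). Bu4NF at 0 °C would unmask the alkoxide, which would displace the ketone-activated ortho-fluoride (intramolecular SNAr) to give the flavanone F5. NaBH4 would give the all-cis alcohol F6, which carries the 8-oxygen as a benzyl ether and would be coupled at C6 with 30 (AgBF4, 2,6-di-tert-butyl-4-methylpyridine) to the dimer alcohol F7. Dess–Martin periodinane would return the lower C4 to the ketone F8, and hydrogenolysis over Pd(OH)2/C would give 38.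

2. Step 11 (Proposed new method). What may go wrong: the same processes as in step 17 on the simpler triflate, above all addition at the wrong aryne carbon and protonation of the aryl anion. Fallback (known reactions only; sets out from 17, comes back at 29): 17 would be silylated to its triethylsilyl ether F9, the aryllithium F2 (made from F1 as above) would add to give the ortho-fluoroaryl ketone F10, Bu4NF would trigger desilylation and SNAr closure to the flavanone F11, and NaBH4 would give 29 directly, since the 8-oxygen is then a benzyl ether from the start.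

3. Step 15. What may go wrong: ipso attack of the cation at the silicon- or boron-bearing carbons, protodesilylation by the acid set free, silver-induced protodeboronation, or O-alkylation of the phenol. Fallback (sets out from 8, 22 and 30, comes back at 38): the order of events would be inverted. The annulation of step 11 would be run on 8 with 22 to give the lower boronate ketone F12, NaBH4 followed by NaOH/H2O2 would give the diol F13, and benzylation of the phenol (BnBr, K2CO3) would give F6. F6 carries neither silicon nor boron and would be coupled with 30 and carried through F7 and F8 to 38 as in the fallback for step 17.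

Further compounds
F1 | step 17 | 1,2-bis(benzyloxy)-3-fluorobenzene | Fc1cccc(OCc2ccccc2)c1OCc1ccccc1
F2 | step 17 | 3,4-bis(benzyloxy)-2-fluorophenyllithium | [Li]c1ccc(OCc2ccccc2)c(OCc2ccccc2)c1F
F3 | step 17 | (2S,3R)-2-(benzyloxy)-3-[4-(benzyloxy)phenyl]-N-methoxy-N-methyl-3-(triethylsilyloxy)propanamide | CON(C)C(=O)[C@@H](OCc1ccccc1)[C@H](O[Si](CC)(CC)CC)c1ccc(OCc2ccccc2)cc1
F4 | step 17 | (2S,3R)-2-(benzyloxy)-3-[4-(benzyloxy)phenyl]-1-[3,4-bis(benzyloxy)-2-fluorophenyl]-3-(triethylsilyloxy)propan-1-one | O=C(c1ccc(OCc2ccccc2)c(OCc2ccccc2)c1F)[C@@H](OCc1ccccc1)[C@H](O[Si](CC)(CC)CC)c1ccc(OCc2ccccc2)cc1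
F5 | step 17 | (2R,3S)-3,7,8-tris(benzyloxy)-2-[4-(benzyloxy)phenyl]chroman-4-one | O=C1c2ccc(OCc3ccccc3)c(OCc3ccccc3)c2O[C@H](c2ccc(OCc3ccccc3)cc2)[C@@H]1OCc1ccccc1
F6 | step 17 | (2R,3R,4R)-3,7,8-tris(benzyloxy)-2-[4-(benzyloxy)phenyl]chroman-4-ol | O[C@@H]1c2ccc(OCc3ccccc3)c(OCc3ccccc3)c2O[C@H](c2ccc(OCc3ccccc3)cc2)[C@@H]1OCc1ccccc1
F7 | step 17 | dimer alcohol: F6 bearing at C6 the upper per-O-benzyl (2R,3R)-flavan-4β-yl unit, lower 4-hydroxyl free | C(c1ccccc1)Oc1ccc([C@H]2Oc3c(cc([C@H]4c5ccc(OCc6ccccc6)c(OCc6ccccc6)c5O[C@H](c5ccc(OCc6ccccc6)c(OCc6ccccc6)c5)[C@@H]4OCc4ccccc4)c(OCc4ccccc4)c3OCc3ccccc3)[C@@H](O)[C@H]2OCc2ccccc2)cc1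
F8 | step 17 | dimer ketone: F7 after oxidation of the lower C4 to the ketone | C(c1ccccc1)Oc1ccc([C@H]2Oc3c(cc([C@H]4c5ccc(OCc6ccccc6)c(OCc6ccccc6)c5O[C@H](c5ccc(OCc6ccccc6)c(OCc6ccccc6)c5)[C@@H]4OCc4ccccc4)c(OCc4ccccc4)c3OCc3ccccc3)C(=O)[C@H]2OCc2ccccc2)cc1
F9 | step 11 | (2S,3R)-2-(benzyloxy)-3-[3,4-bis(benzyloxy)phenyl]-N-methoxy-N-methyl-3-(triethylsilyloxy)propanamide | CON(C)C(=O)[C@@H](OCc1ccccc1)[C@H](O[Si](CC)(CC)CC)c1ccc(OCc2ccccc2)c(OCc2ccccc2)c1
F10 | step 11 | (2S,3R)-2-(benzyloxy)-3-[3,4-bis(benzyloxy)phenyl]-1-[3,4-bis(benzyloxy)-2-fluorophenyl]-3-(triethylsilyloxy)propan-1-one | O=C(c1ccc(OCc2ccccc2)c(OCc2ccccc2)c1F)[C@@H](OCc1ccccc1)[C@H](O[Si](CC)(CC)CC)c1ccc(OCc2ccccc2)c(OCc2ccccc2)c1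
F11 | step 11 | (2R,3S)-3,7,8-tris(benzyloxy)-2-[3,4-bis(benzyloxy)phenyl]chroman-4-one | O=C1c2ccc(OCc3ccccc3)c(OCc3ccccc3)c2O[C@H](c2ccc(OCc3ccccc3)c(OCc3ccccc3)c2)[C@@H]1OCc1ccccc1
F12 | step 15 | (2R,3S)-3,7-bis(benzyloxy)-2-[4-(benzyloxy)phenyl]-8-(Bpin)chroman-4-one | O=C1c2ccc(OCc3ccccc3)c(B3OC(C)(C)C(C)(C)O3)c2O[C@H](c2ccc(OCc3ccccc3)cc2)[C@@H]1OCc1ccccc1
F13 | step 15 | (2R,3R,4R)-3,7-bis(benzyloxy)-2-[4-(benzyloxy)phenyl]chromane-4,8-diol | O[C@@H]1c2ccc(OCc3ccccc3)c(O)c2O[C@H](c2ccc(OCc3ccccc3)cc2)[C@@H]1OCc1ccccc1
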